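Partner A, at 12.1 mM, is charged above the substrate, at 11 mM, and both consume partner B.

all flasks: substrate 11 mM
- Tuesday's: partner A 12.1 mM; partner B 11 mM; run made earlier
- Wednesday's: partner A 8.1 mM; partner B 11 mM; run made earlier
- Saturday's: partner A 18 mM; partner B 11 mM; run made earlier
- theta: partner A 12.1 mM; partner B 11.0 mM; a single well-mixed tank run continuously and read at steady state, 25.0 h in it on average
- epsilon: partner A 12.1 mM; partner B 11.0 mM; one stirred flow tank at steady state, fed with the mixture as stated, mean residence time 5.0 h
- eta: partner A 12.1 mM; partner B 11.0 mM; a closed flask charged with all of it at once and left for 5.0 h; time 5.0 h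
- gamma: partner A 12.1 mM (fed, over 5.00 h); partner B 11.0 mM; all but partner A at the start; partner A goes in evenly over 5.00 h, the run ends at 5.0 h; time 5.0 h

| run | time / h | open intermediate / % | target / % |
|---|---|---|---|
| Tuesday's | 0.667 | 8 | 3 |
| Tuesday's | 2.00 | 16 | 0 |
| Tuesday's | 3.00 | 21 | 1 |
| Tuesday's | 5.00 | 18 | 0 |
| Wednesday's | 0.250 | 3 | 1 |
| Wednesday's | 0.500 | 5 | 0 |
| Wednesday's | 1.33 | 12 | 3 |
| Wednesday's | 3.00 | 17 | 3 |
| Saturday's | 0.250 | 2 | 0 |
| Saturday's | 0.500 | 6 | 0 |
| Saturday's | 1.33 | 14 | 0 |
| Saturday's | 3.00 | 12 | 4 |

(readings scatter by 2 percentage points)

* the set-up with the highest amount of open intermediate at the outlet or at the end, in percent of the substrate put in ("none" if the first two lie within 2 percentage points) (theta / epsilon / eta / gamma / none)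
* amount of open intermediate at the outlet or at the end, in percent of the substrate put in, theta
* amount of open intermediate at the outlet or at the end, in percent of the substrate put in, epsilon
* amount of open intermediate at the outlet or at the end, in percent of the substrate put in, eta
* amount of open intermediate at the outlet or at the end, in percent of the substrate put in, gamma

- percent here means substrate units held: one homo product counts as two
- the stated concentrations are those of everything mixed, before any reaction; amounts are the same in each set-up
- the numbers in the tables scatter with a standard deviation of 2 percentage points
- steps under discussion: open intermediate + second intermediate <-> target; substrate + partner B -> open intermediate; 2 open intermediate -> homo product; partner B + partner A -> second intermediate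
- the feed brings no volume worth counting
- the earlier runs were made in a closed, stirred flask

My zero of the scale is the symmetric case, in which substrate and partner A react equally fast per mM. Substrate then takes 47.6 % of the partner B consumed at the start. This fraction, substrate concentration over the sum of substrate and partner A concentrations, is the substrate's share, a selectivity. Wednesday's and Saturday's charges give shares in the ratio 1.52, and their open intermediate readings at 3.00 h stand in the ratio 1.42, each reading carrying a scatter of 2 percentage points.

Eta repeats Tuesday's charge in a closed flask, so I take Tuesday's reading at 5.00 h, 18 %, for eta. In gamma, partner A averages half its charge over the dosing, counting none consumed, which lifts the share to 64.5 %. Scaling the reading by the two shares gives an estimate of 24.4 % for gamma, a gap of 6.4 points over eta against a margin of 2 points, so I choose gamma, leaving the two flow tanks, theta and epsilon, unreckoned.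

The forecast says none, with 7.5 % for theta, 11 % for epsilon, 16.5 % for eta and 17.5 % for gamma, of which it says “the extra intermediate mostly dimerises”.

The simulation gives gamma as best, with 11.9 % for theta, 14.0 % for epsilon, 18.6 % for eta and 27.1 % for gamma.

    open intermediate + second intermediate ⇌ target (K = 1200 /M, k = 0.00430 /M/s)
    substrate + partner B → open intermediate (k = 0.00270 /M/s)
    2 open intermediate → homo product (k = 7.00 × 10⁻⁴ /M/s)
    partner B + partner A → second intermediate (k = 0.00660 /M/s)

In eta, with the other concentrations as charged, partner B has a half-life of 2.4 h by partner A alone, shorter than the 6.5 h of substrate by the making of open intermediate alone. With substrate and partner B charged alike, these times put the substrate's share at the charge in eta at 27.0 %, below the symmetric 47.6 %, and doubling the first time for gamma's average partner A, counting none consumed, gives a share of 42.5 %.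

(The readings are simulated with made-up constants, noise included.)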